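**Plan**
- Retrosynthesis: the two esters and the C7=C8 unsaturation go first. C6–O and C5–H are then cut together (hydroboration of C5=C6), followed by C4–isopropyl (1,2-addition to a C4 ketone) and C1–CH3 (conjugate addition to a C5=C1 enone). Last, the seven-membered ring (C1, C5–C10) is contracted to a benzene ring by excising C5.
- Enabling feature: in the seven-membered ring, C8–CH3 and C9=O lie para and meta to ring-fusion C1, and ring-fusion C5 is α to C4 (a former ketone). The ring is therefore a 2-methylanisole ring plus one carbene carbon, so a C4 diazoketone tethered through C3–C2 can insert C5 into the arene (Buchner reaction) and close the five-membered ring in the same event.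
- Forward order: aldol (C2–C3), silylation, diazo transfer; five-membered ring closure with benzene-to-cycloheptatriene expansion; C9 ketal; CH3 to C1; isopropyl to C4; H/OH across C5=C6; two esterifications; ketone release, C7=C8 dehydrogenation, phenol release.
- Stereochemistry: only C2 is set by catalysis (proline aldol). C1 and C4 are set by additions anti to the C2 silyloxy group, and C5/C6 by syn hydroboration anti to the C1 methyl and C4 isopropyl groups.

Key step: step 4

Remark: daucane numbering is used (C1 quaternary ring-fusion C, C2 CH–OAc, C3 CH2, C4 C(OH)(iPr), C5 ring-fusion CH, C6 CH–O-aroyl, C7=C8(CH3), C9 C=O, C10 CH2; α = face opposite the C1 methyl); 1 and 17 are assumed purchasable; compounds 10–21 are carried as C8 epimer mixtures, which is harmless because C8 becomes sp2 again in step 13.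

Step 1
Reactants: 1 3-methoxy-4-methylbenzaldehyde; 2 acetone
Product: 3 (R)-4-hydroxy-4-(3-methoxy-4-methylphenyl)butan-2-one
Conditions: L-proline (30 mol %), acetone/DMSO 1:4, 23 °C
Reagents that add atoms: acetone, CC(C)=O
Why: Proline-catalysed direct aldol addition (Hajos–Parrish type enamine catalysis); the acetone enamine should add through the carboxylic acid-directed chair transition state to give the (R)-carbinol (C2), with only moderate enantioselectivity expected for this electron-rich aldehyde.

Step 2
Reactants: 3 (R)-aldol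
Product: 4 (R)-4-(tert-butyldimethylsilyloxy)-4-(3-methoxy-4-methylphenyl)butan-2-one
Conditions: TBSOTf, 2,6-lutidine, CH2Cl2, −78 → 0 °C
Reagents that add atoms: tert-butyldimethylsilyl triflate, CC(C)(C)[Si](C)(C)OS(=O)(=O)C(F)(F)F
Why: Silylation of a secondary alcohol with a silyl triflate and a hindered base at low temperature, which should avoid retro-aldol cleavage and β-elimination.

Step 3
Reactants: 4 silyl ether
Product: 6 (R)-4-(tert-butyldimethylsilyloxy)-1-diazo-4-(3-methoxy-4-methylphenyl)butan-2-one, via trifluoroacetyl diketone 5 (not isolated)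
Conditions: LiHMDS, THF, −78 °C; CF3CO2CH2CF3; then MsN3, Et3N, H2O, MeCN, 23 °C
Reagents that add atoms: methanesulfonyl azide, CS(=O)(=O)N=[N+]=[N-]
Why: Detrifluoroacetylative (Regitz-type) diazo transfer: the kinetic methyl enolate is acylated to 5, and azide transfer with loss of the trifluoroacetyl group should give the terminal diazoketone without touching the silyloxy stereocentre.

Step 4
Reactants: 6 diazoketone
Product: 9 (R)-3-(tert-butyldimethylsilyloxy)-5-methoxy-6-methyl-3,4-dihydroazulen-1(2H)-one, via norcaradiene 7 (not isolated), via 8aH-azulenone 8 (not isolated)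
Conditions: Rh2(OAc)4 (1 mol %), CH2Cl2, 40 °C, slow addition of 6; then Et3N, 23 °C
Reagents that add atoms: none
Why: Rh2(OAc)4 turns the diazoketone into an electrophilic Rh2(OAc)4-bound carbene that cyclopropanates the arene bond between future C1 (ipso) and C6 (ortho) to give norcaradiene 7, whose cyclohexadiene opens by disrotatory 6π electrocyclic cleavage of the shared cyclopropane bond, so the benzene ring becomes the cycloheptatriene of 8 (intramolecular Buchner reaction; closest precedent is the cyclisation of 1-diazo-4-arylbutan-2-ones to dihydroazulenones). The five-membered ring closes by bonding of the carbene carbon C5 to the ipso carbon within the [2+1] addition (5-exo mode), whereas the seven-membered ring is not closed separately but arises by one-carbon expansion of the six-membered ring. Et3N then moves the doubly allylic α-keto hydrogen from C5 to C10, giving the conjugated tetrasubstituted enone 9, which can no longer aromatise to a tetralone. The only new stereocentre (C5 in 8) is transient and is erased in 9, so C2 remains the sole stereocentre. Regioselectivity between the two ortho carbons is required and should be secured because the ortho carbon para to OCH3 is both the more nucleophilic and the unhindered one, which places OCH3 on C9 and CH3 on C8. Chemoselectivity over aromatic C–H insertion and ylide formation should follow from the weakly electrophilic carboxylate catalyst, the poor donor ability of the silyl ether oxygen and the absence of an aliphatic C–H five atoms from the carbene.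

Step 5
Reactants: 9 dihydroazulenone enol ether
Product: 10 C9 ethylene ketal of the C4(=O)–C5=C1/C6=C7 dienone (2R)
Conditions: HOCH2CH2OH, PPTS (cat.), 4 Å MS, CH2Cl2, 23 °C
Reagents that add atoms: ethylene glycol, OCCO
Why: Acid-catalysed exchange of the methyl enol ether for a dioxolane (transketalisation); protonation at C8 is expected because it leaves C6=C7 conjugated with the enone, as in the formation of β,γ-unsaturated ketals from dienol ethers.

Step 6
Reactants: 10 dienone ketal
Product: 13 (1S,2R)-enone with C1 methyl and C5=C6 conjugated to C4=O, via silyl dienol ether 11 (not isolated), via deconjugated ketone 12 (not isolated)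
Conditions: Me2CuLi (from MeLi and CuI), TMSCl, THF, −78 → −30 °C; aq. NH4Cl; then DBU (0.2 equiv), CH2Cl2, 0 °C
Reagents that add atoms: lithium dimethylcuprate, [Li+].C[Cu-]C
Why: TMSCl-accelerated cuprate 1,4-addition to the 4-silyloxycyclopentenone should occur anti to the adjacent C2 silyloxy group (as in three-component prostaglandin couplings), setting quaternary C1; hydrolysis of 11 and DBU-mediated prototropy then move C6=C7 of 12 into conjugation as C5=C6.

Step 7
Reactants: 13 enone
Product: 14 (1S,2R,4R)-tertiary allylic alcohol (C4 OH α, isopropyl β)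
Conditions: iPrLi, CeCl3, THF, −78 °C
Reagents that add atoms: isopropyllithium, [Li]C(C)C
Why: Organocerium 1,2-addition (low basicity suppresses enolisation, β-elimination and reduction) from the face anti to the C2 silyloxy group, as in additions to 4-silyloxycyclopentenones, should set C4 with OH cis to OTBS.

Step 8
Reactants: 14 allylic alcohol
Product: 16 (1S,2R,4R,5R,6R)-4,6-diol with trans ring fusion, via alkylborane 15 (not isolated)
Conditions: BH3·THF, THF, 0 → 23 °C; then NaOH, H2O2, 0 → 23 °C
Reagents that add atoms: hydrogen peroxide, OO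
Why: Hydroboration–oxidation: syn anti-Markovnikov addition with boron on the less substituted C6 from the α face, opposite the C1 methyl and C4 isopropyl groups flanking C5, should set C5–H and C6–OH cis and give the trans ring fusion, as with Δ5-steroids.

Step 9
Reactants: 16 diol; 17 4-acetoxybenzoyl chloride
Product: 18 C6 4-acetoxybenzoate
Conditions: 17, Et3N, DMAP (cat.), CH2Cl2, 0 → 23 °C
Reagents that add atoms: 4-acetoxybenzoyl chloride, CC(=O)Oc1ccc(cc1)C(Cl)=O
Why: DMAP-catalysed acylation of the secondary C6 alcohol; the tertiary C4 alcohol is too hindered to react.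

Step 10
Reactants: 18 silyl ether ester
Product: 19 C2 alcohol
Conditions: TBAF, AcOH, THF, 23 °C
Reagents that add atoms: none
Why: Fluoride-mediated cleavage of the silyl ether, buffered with acetic acid so that the aryl acetate and the benzoate should survive.

Step 11
Reactants: 19 C2 alcohol
Product: 20 C2 acetate
Conditions: Ac2O, pyridine, DMAP (cat.), 23 °C
Reagents that add atoms: acetic anhydride, CC(=O)OC(C)=O
Why: Nucleophile-catalysed acetylation of the secondary C2 alcohol; the tertiary alcohol stays free, and any phenol freed in step 10 would be re-acetylated to the same compound.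

Step 12
Reactants: 20 ketal
Product: 21 C9 ketone
Conditions: HCl (1 M aq.), THF, 23 °C
Reagents that add atoms: water, O
Why: Acid-catalysed ketal hydrolysis; the esters and the tertiary alcohol should tolerate dilute acid at room temperature.

Step 13
Reactants: 21 ketone
Product: 22 C7=C8 enone (phenol still acetylated)
Conditions: IBX, DMSO, 70 °C
Reagents that add atoms: none
Why: IBX-mediated α,β-dehydrogenation of a ketone; only C7=C8 can form because C10 is attached to quaternary C1, and both C8 epimers converge.

Step 14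
Reactants: 22 aryl acetate
Product: 23 target
Conditions: NH4OAc, MeOH/H2O 4:1, 23 °C
Reagents that add atoms: none
Why: Chemoselective solvolysis of the phenolic acetate (phenoxide is the better leaving group) in the presence of the alkyl acetate and the benzoate under near-neutral conditions.

**Compound list**
1 | 3-methoxy-4-methylbenzaldehyde | O=Cc1ccc(C)c(OC)c1 | starting material
2 | acetone | CC(C)=O | starting material
3 | (R)-4-hydroxy-4-(3-methoxy-4-methylphenyl)butan-2-one | CC(=O)C[C@@H](O)c1ccc(C)c(OC)c1 | intermediate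
4 | (R)-4-(tert-butyldimethylsilyloxy)-4-(3-methoxy-4-methylphenyl)butan-2-one | CC(=O)C[C@@H](O[Si](C)(C)C(C)(C)C)c1ccc(C)c(OC)c1 | intermediate
5 | (R)-6-(tert-butyldimethylsilyloxy)-1,1,1-trifluoro-6-(3-methoxy-4-methylphenyl)hexane-2,4-dione (not isolated) | O=C(CC(=O)C[C@@H](O[Si](C)(C)C(C)(C)C)c1ccc(C)c(OC)c1)C(F)(F)F | intermediate
6 | (R)-4-(tert-butyldimethylsilyloxy)-1-diazo-4-(3-methoxy-4-methylphenyl)butan-2-one | [N-]=[N+]=CC(=O)C[C@@H](O[Si](C)(C)C(C)(C)C)c1ccc(C)c(OC)c1 | intermediate
7 | norcaradiene: cyclopropane C1–C5–C6, diene C7=C8–C9=C10, C4 ketone, C2 (R)-OTBS, new ring-fusion centres unassigned (not isolated) | CC(C)(C)[Si](C)(C)O[C@@H]1CC(=O)C2C3C=C(C)C(OC)=CC123 | intermediate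
8 | (3R)-3-(tert-butyldimethylsilyloxy)-5-methoxy-6-methyl-3,8a-dihydroazulen-1(2H)-one, C8a epimers (not isolated) | CC(C)(C)[Si](C)(C)O[C@@H]1CC(=O)C2C=CC(C)=C(OC)C=C12 | intermediate
9 | (R)-3-(tert-butyldimethylsilyloxy)-5-methoxy-6-methyl-3,4-dihydroazulen-1(2H)-one (C5=C1, C6=C7, C8=C9 in daucane numbering) | CC(C)(C)[Si](C)(C)O[C@@H]1CC(=O)C2=C1CC(OC)=C(C)C=C2 | intermediate
10 | C9 ethylene ketal, C4 ketone, C5=C1 and C6=C7, C8–H, (2R)-OTBS | CC(C)(C)[Si](C)(C)O[C@@H]1CC(=O)C2=C1CC3(OCCO3)C(C)C=C2 | intermediate
11 | C4 trimethylsilyl dienol ether (C4=C5, C6=C7), C1 methyl β, C2 OTBS α (not isolated) | CC(C)(C)[Si](C)(C)O[C@@H]1CC(O[Si](C)(C)C)=C2C=CC(C)C3(OCCO3)C[C@]12C | intermediate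
12 | deconjugated ketone: C4=O, C5–H (epimers), C6=C7, (1S,2R) (not isolated) | CC(C)(C)[Si](C)(C)O[C@@H]1CC(=O)C2C=CC(C)C3(OCCO3)C[C@]12C | intermediate
13 | (1S,2R)-enone: C4=O conjugated with C5=C6, C1 methyl β, C2 OTBS α, C9 ethylene ketal | CC(C)(C)[Si](C)(C)O[C@@H]1CC(=O)C2=CCC(C)C3(OCCO3)C[C@]12C | intermediate
14 | (1S,2R,4R)-C4 tertiary alcohol (OH α, isopropyl β), C5=C6, C2 OTBS, C9 ketal | CC(C)(C)[Si](C)(C)O[C@@H]1C[C@@](O)(C(C)C)C2=CCC(C)C3(OCCO3)C[C@]12C | intermediate
15 | C6 alkylborane adduct of 14, drawn as the monoalkylborane (C5–H α, C6–B α) (not isolated) | CC(C)(C)[Si](C)(C)O[C@@H]1C[C@@](O)(C(C)C)[C@H]2[C@H](B)CC(C)C3(OCCO3)C[C@]12C | intermediate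
16 | (1S,2R,4R,5R,6R)-4,6-diol, trans-fused, C2 OTBS, C9 ketal | CC(C)(C)[Si](C)(C)O[C@@H]1C[C@@](O)(C(C)C)[C@H]2[C@H](O)CC(C)C3(OCCO3)C[C@]12C | intermediate
17 | 4-acetoxybenzoyl chloride | CC(=O)Oc1ccc(cc1)C(Cl)=O | starting material
18 | C6 4-acetoxybenzoate of 16 | CC(C)(C)[Si](C)(C)O[C@@H]1C[C@@](O)(C(C)C)[C@H]2[C@H](OC(=O)c3ccc(OC(C)=O)cc3)CC(C)C4(OCCO4)C[C@]12C | intermediate
19 | C2 alcohol (2,4-diol, C6 4-acetoxybenzoate, C9 ketal) | O[C@@H]1C[C@@](O)(C(C)C)[C@H]2[C@H](OC(=O)c3ccc(OC(C)=O)cc3)CC(C)C4(OCCO4)C[C@]12C | intermediate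
20 | C2 acetate, C6 4-acetoxybenzoate, C9 ketal | CC(=O)O[C@@H]1C[C@@](O)(C(C)C)[C@H]2[C@H](OC(=O)c3ccc(OC(C)=O)cc3)CC(C)C4(OCCO4)C[C@]12C | intermediate
21 | C9 ketone (7,8-dihydro, C8 epimers), C2 acetate, C6 4-acetoxybenzoate | CC(=O)O[C@@H]1C[C@@](O)(C(C)C)[C@H]2[C@H](OC(=O)c3ccc(OC(C)=O)cc3)CC(C)C(=O)C[C@]12C | intermediate
22 | (1S,2R,4R,5R,6R)-7-en-9-one, C2 acetate, C6 4-acetoxybenzoate | CC(=O)O[C@@H]1C[C@@](O)(C(C)C)[C@H]2[C@H](OC(=O)c3ccc(OC(C)=O)cc3)C=C(C)C(=O)C[C@]12C | intermediate
23 | target, (1S,2R,4R,5R,6R) in daucane numbering: 2α-acetoxy-4α-hydroxy-6α-(4-hydroxybenzoyloxy)-dauc-7-en-9-one | CC(=O)O[C@@H]1C[C@@](O)(C(C)C)[C@H]2[C@H](OC(=O)c3ccc(O)cc3)C=C(C)C(=O)C[C@]12C | target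

**Step count and risks**
Total steps: 14. Longest linear sequence: 14 (from 1).

Steps most likely to fail:

1. Step 6. The risk is loss of the C2 silyloxy group by E1cB elimination during the base-mediated double-bond shift, alongside a sluggish 1,4-addition to the tetrasubstituted enone. The fallback sets out from 12 and reinstalls the C2 oxygen instead of carrying it. Excess DBU (CH2Cl2, 23 °C) would drive both elimination and conjugation to the cross-conjugated dienone F1. H2O2/NaOH (MeOH, 0 °C) should epoxidise the disubstituted cyclopentenone double bond from the α face, anti to the C1 methyl (Weitz–Scheffer epoxidation), giving epoxy ketone F2. SmI2 (THF/MeOH, −78 °C) should cleave the Cα–O bond to the β-hydroxy enone F3, and TBSOTf/2,6-lutidine returns to 13.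

2. Step 5. The risk is protonation of the trienol ether at C6 instead of C8, which leaves the double bond at C7=C8 where base cannot bring it into conjugation with C4. The fallback sets out from 9 and uses the allylic ketal F4 as formed. Me2CuLi/TMSCl should give the regiodefined silyl enol ether F5, kept without hydrolysis. H2 over Pd/C (EtOAc) should saturate C7=C8 to give F6, and Pd(OAc)2 in MeCN (Saegusa–Ito oxidation) should introduce C5=C6 and return to 13.

3. Step 8. The risk is slow hydroboration of an alkene flanked by two quaternary carbons, with erosion of α-face selectivity by the allylic oxygen. The fallback sets out from 14 and delivers hydrogen and the oxygen surrogate from a silicon tether on the α-oriented C4 oxygen. (HMe2Si)2NH should give the hydrosilyl ether F7. H2PtCl6-catalysed intramolecular hydrosilylation (5-endo) should place H on C5 and Si on C6 on the α face, giving oxasilolane F8. Tamao–Fleming oxidation (H2O2, KF, KHCO3, THF/MeOH) returns to 16.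

**Further compounds**
F1 | step 6 | cross-conjugated dienone: C2=C3–C4(=O)–C5=C6, C1 methyl β, C9 ketal | C1=CC(=O)C2=CCC(C)C3(OCCO3)C[C@]12C
F2 | step 6 | 2α,3α-epoxy ketone with C5=C6 enone | O1[C@@H]2[C@H]1C(=O)C3=CCC(C)C4(OCCO4)C[C@]23C
F3 | step 6 | 2α-hydroxy enone (desilyl 13) | O[C@@H]1CC(=O)C2=CCC(C)C3(OCCO3)C[C@]12C
F4 | step 5 | allylic ketal isomer of 10: C5=C1 enone, C6H2, C7=C8 | CC(C)(C)[Si](C)(C)O[C@@H]1CC(=O)C2=C1CC3(OCCO3)C(C)=CC2
F5 | step 5 | C4 trimethylsilyl enol ether (C4=C5), C1 methyl β, C7=C8 | CC(C)(C)[Si](C)(C)O[C@@H]1CC(O[Si](C)(C)C)=C2CC=C(C)C3(OCCO3)C[C@]12C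
F6 | step 5 | C4 trimethylsilyl enol ether (C4=C5), C7–C8 saturated | CC(C)(C)[Si](C)(C)O[C@@H]1CC(O[Si](C)(C)C)=C2CCC(C)C3(OCCO3)C[C@]12C
F7 | step 8 | C4 O-dimethylsilyl (Si–H) ether of 14 | CC(C)(C)[Si](C)(C)O[C@@H]1C[C@@](O[SiH](C)C)(C(C)C)C2=CCC(C)C3(OCCO3)C[C@]12C
F8 | step 8 | oxasilolane bridging C4–O and C6 (C5–H α, C6–Si α) | CC(C)(C)[Si](C)(C)O[C@@H]1C[C@@](O4)(C(C)C)[C@H]2[C@H]([Si]4(C)C)CC(C)C3(OCCO3)C[C@]12C
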